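The product Q is read beside G, and late in the two earlier runs, cedar and ash, the two peaks keep a near-steady proportion.

common to all: L 3.3 mM (held); E 0.17 mol%
- cedar: J 0.025 M; run made earlier
- ash: J 0.038 M; run made earlier
- flask: J 0.050 M; time 3.0 h

- cedar (time / h: Q / %, G / %): 0.167: 16, 15; 0.333: 29, 27; 0.667: 36, 32; 1.00: 37, 30; 2.00: 34, 26; 4.00: 29, 27
- ash (time / h: Q / %, G / %): 0.167: 15, 16; 0.333: 29, 27; 0.667: 35, 29; 1.00: 35, 29; 2.00: 28, 26; 4.00: 28, 22

(scatter of a reading: 2 percentage points)

- at the start none of L is in solution

- the moment within 3.0 h at which there is most Q
- the amount of Q, in percent of the J charged, at that time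

Summed over the readings at 2.00 h and 4.00 h of both runs, Q over G gives ρ, the late ratio of Q to G, 1.18. These late readings play no part in the peak means below, so ρ opens two separate ways to the top of Q in the flask, which holds J at 0.050 M.

The first way uses Q readings. The mean of the readings at 0.667 h and 1.00 h falls from 36.5% in cedar to 35.0% in ash, and a straight line in the charge of J carries it to an estimate of 33.6% at the charge of the flask. The second way uses G readings. The same means, 31.0% and 29.0%, run on to 27.2% of G, and ρ turns that into 32.0% of Q. The two ways part by 1.6 percentage points, less than the scatter of a single reading, 2 points, so neither is caught cheating. This reckoning therefore takes their mean, 32.8%, at a time between 0.667 h and 1.00 h, the span that holds the highest readings of Q and of G in both runs.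

The forecast, a little above this reckoning, puts 34% at 0.8 h, on the ground that “Q then slowly decays, and a little faster at the higher loading”.

The flask gives 34.6% at 0.702 h, inside that span and 1.8 points above the reckoning.

    L ⇌ Z, rate k1*(csat - [Z]) (kL = 0.900 min⁻¹)
    G + E ⇌ Q + E, rate k2*[E]*[G] forward; the back reaction follows from the equilibrium constant (K = 1.20, k = 15000 L mol⁻¹ min⁻¹)
    J + Z + E ⇌ E + G (K = 940 L mol⁻¹, k = 4.40 × 10⁵ L² mol⁻² min⁻¹)
    J + G → X (k = 0.980 L mol⁻¹ min⁻¹)

Here Z is dissolved L, and X is a further product. In the flask at 3.00 h the step from J + G to X uses G at 0.0023 of the forward rate of G to Q, and Q over G stands at 1.20, a held ratio of the kind usually called thermodynamic control. At 0.702 h, ρ times the flask's 28.8% of G comes to 34.0%, beside 34.6% of Q.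

In the neighbour flask with E at a quarter of the loading, 0.043 mol%, ρ times its 18.3% of G at 3.00 h gives 21.6% of Q. The computed neighbour holds 22.1% of Q at that time.

(The readings stem from a simulated flask from invented constants, and the scatter is random.)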